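The larch flask was to be read at 30 h, so I set every clock I could read from the earlier runs against that time.

| flask | substrate | temperature | remark | time |
|---|---|---|---|---|
| larch | 10 mM | 5 °C | the very flask that is asked about, followed so far |  |
| elm | 10 mM | 0 °C | run made earlier |  |
| flask | 10 mM | 5 °C |  | 30 h |

| run | time / h | target / % | substrate / % |
|---|---|---|---|
| larch | 2.50 | 50.1 | 37.9 |
| larch | 5.00 | 59.1 | 14.6 |
| larch | 8.00 | 52.5 | 4.8 |
| larch | 10.0 | 46.3 | 2.0 |
| larch | 12.0 | 39.8 | 1.4 |
| larch | 15.0 | 31.8 | 0.6 |
| larch | 20.0 | 21.0 | 0 |
| elm | 2.50 | 33.9 | 59.7 |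
| elm | 5.00 | 50.2 | 37.0 |
| elm | 8.00 | 57.4 | 20.5 |
| elm | 10.0 | 58.5 | 14.0 |
| elm | 12.0 | 58.2 | 9.3 |
| elm | 15.0 | 54.4 | 5.7 |
| elm | 20.0 | 47.4 | 2.6 |

(readings scatter by 0.3 percentage points)

- target taken out counts as made
- on the list of suspects stand: substrate <-> other conformer; substrate -> target; other conformer -> isomer of the product; target <-> isomer of the product; target -> over-reaction product
- additions bring no volume worth counting

- east: at 30 h raise the temperature by 20 K, then wait 30 h
- south-west: at 30 h take out 90% of the target then present, then wait 30 h
- north: at 30 h add substrate, 50.0% of the amount charged, then wait 30 h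
- south: change nothing and wait 30 h more

- target, in percent of the substrate first charged, at 30 h
- the remedy with the largest gain of target, or "none" below 2 percentage points (east / south-west / north / south / none)
- target present, with what was taken out counted in, in percent of the substrate first charged, after east
- target present, with what was taken out counted in, in percent of the substrate first charged, after south

The first rung in the larch flask was the substrate's clock: c(substrate) fell from 37.9% at 2.50 h to 4.8% at 8.00 h, a decay time of 2.66 h. The highest reading of c(target), 59.1% at 5.00 h, came on this rung.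

The next rung was the tail time, 12.5 h, the time in which c(target) falls by a factor of e once hardly any substrate feeds it. I read it from 39.8% at 12.0 h and 21.0% at 20.0 h.

Because the substrate's clock was shorter, I let the tail carry the larch flask from the last reading to 30 h, 0.800 tail times later. That gave 9.44% at 30 h, and 0.859% after south.

For east, the elm run's substrate clock of 5.15 h showed 1.94 times the speed per step from elm to larch. I counted the rise of 20 K as 4 such steps. Assuming the tail sped up alike, its time became 0.896 h, so 33.5 tail times fitted into the wait, and I reckoned target after east as lost.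

For north, counting every added substrate as target, I reckoned the new batch at 5.77%, or 6.63% in total. South-west counted 8.59%. Neither beat 9.44% by the margin, so I chose none.

The forecast gave 9%, 0.05% after east, 0.7% after south, a south below mine, and none, saying “nothing gains, so none”.

The flask gave 9.30% at 30 h, 0% after east and 1.71% after south; the best choice was none.

    substrate ⇌ other conformer (K = 0.480, k = 7.00 × 10⁻⁴ min⁻¹, Ea = 85.0 kJ mol⁻¹, ΔH = −28.0 kJ mol⁻¹)
    substrate → target (k = 0.00600 min⁻¹, Ea = 86.0 kJ mol⁻¹)
    other conformer → isomer of the product (k = 0.00200 min⁻¹, Ea = 99.0 kJ mol⁻¹)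
    target ⇌ isomer of the product (K = 1.90, k = 2.20 × 10⁻⁴ min⁻¹, Ea = 90.0 kJ mol⁻¹, ΔH = −45.0 kJ mol⁻¹)
    target → over-reaction product (k = 0.00130 min⁻¹, Ea = 90.0 kJ mol⁻¹)
    (constants at 5 °C)

From the reading of 21.0% to the 9.30% of the larch flask, the tail time came to 12.3 h, close to 12.5 h. South lay 0.85 percentage points above my figure, and south-west gained 0.17 points, less than the margin of 2 points. The larch flask was not at rest at 30 h. For a flask left until 2.0 d, the tail time gave 2.20%, and that flask held 2.80%, so the fall had slowed. At 300 h, target stood at 0.295%, isomer of the product had gone from 16.4% to 3.62%, and over-reaction product had risen from 74.2% to 96.1%.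

The readings come from a simulation for substances that don't exist; the scatter is artificial.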